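## Retrosynthetic overview

1. Target ⇒ C3–O acylation with (2E)-oct-2-enoic acid and C5′–O desilylation of a 2-methyl-5-alkyl-decahydroquinolin-3-ol.
2. C8a (hydride under N–Al control) and C4a/C5 (hydroxyl-directed hydrogenation) ⇐ a 2,3,4,6,7,8-hexahydroquinoline (1-azadiene) that carries only the C2, C3 and C5′ centres.
3. Both rings ⇐ one acyclic amino 1,5-diketone in one flask, as in the presumed biogenesis: piperidine ring first (amine + ketone → Δ1-piperideine), carbocycle second (enamine aldol C4a–C5, then dehydration).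
4. Amino 1,5-diketone ⇐ 2,6-dialkylpyridine (Birch reduction, hydrolysis) ⇐ 2,6-dibromopyridine by B-alkyl Suzuki and Sonogashira couplings.
5. Fragments: (R)-1,2-epoxypentane + allyl Grignard (C5′); N-Boc-D-alanine Weinreb amide → ynone → asymmetric transfer hydrogenation (C2, C3).

Assumption: the presumed biogenesis is taken to be a linear, alanine-derived 2-amino-3-hydroxy-6,10-diketone that closes the piperidine ring by amine–ketone condensation and the carbocycle by enamine aldol condensation, followed by reductions; atoms are labelled by decahydroquinoline numbering (side-chain carbinol = C5′).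

## Route

Step 1
Reactants: 1 (2R)-2-propyloxirane; 2 allylmagnesium bromide
Product: 4 triisopropyl{[(4R)-oct-7-en-4-yl]oxy}silane, via magnesium alkoxide 3 (not isolated)
Conditions: CuI (10 mol %), Et2O, −30 → 0 °C; then TIPSOTf, 0 °C → rt
Reagents that add atoms: triisopropylsilyl trifluoromethanesulfonate (TIPSOTf), CC(C)[Si](C(C)C)(C(C)C)OS(=O)(=O)C(F)(F)F
Why: Copper-catalysed SN2 opening of the epoxide at its unsubstituted carbon by the Grignard reagent leaves the (R)-carbinol centre (later C5′) untouched, and the magnesium alkoxide is O-silylated in the same flask (Grignard epoxide opening, silyl ether formation).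

Step 2
Reactants: 4 triisopropyl{[(4R)-oct-7-en-4-yl]oxy}silane; 5 2,6-dibromopyridine
Product: 7 2-bromo-6-[(5R)-5-(triisopropylsilyloxy)octyl]pyridine, via alkylborane 6 (not isolated)
Conditions: 9-BBN (1.2 equiv), THF, 0 °C → rt; then 5 (3 equiv), Pd(dppf)Cl2 (5 mol %), K3PO4 (3 M aq.), DMF, 60 °C
Reagents that add atoms: none
Why: Anti-Markovnikov hydroboration followed by B-alkyl Suzuki–Miyaura coupling joins C1′ to the future C5; the threefold excess of dibromide keeps the coupling at the mono stage and no stereocentre is touched.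

Step 3
Reactants: 8 tert-butyl [(2R)-1-[methoxy(methyl)amino]-1-oxopropan-2-yl]carbamate; 9 lithium (trimethylsilyl)acetylide
Product: 10 tert-butyl [(2R)-3-oxo-5-(trimethylsilyl)pent-4-yn-2-yl]carbamate
Conditions: 9 (2.5 equiv), THF, −78 → −20 °C; then 1 M HCl (aq.), 0 °C
Reagents that add atoms: none
Why: Weinreb ketone synthesis, in which the chelated tetrahedral adduct prevents over-addition, the acidic quench keeps the released N,O-dimethylhydroxylamine from adding to the ynone, and the α-centre (later C2) does not epimerise at low temperature.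

Step 4
Reactants: 10 tert-butyl [(2R)-3-oxo-5-(trimethylsilyl)pent-4-yn-2-yl]carbamate
Product: 12 tert-butyl [(2R,3R)-3-hydroxypent-4-yn-2-yl]carbamate, via silyl alkynol 11 (not isolated)
Conditions: Ru[(S,S)-TsDPEN](p-cymene) (1 mol %), i-PrOH, rt; then K2CO3 (cat.), MeOH, rt
Reagents that add atoms: none
Why: Noyori asymmetric transfer hydrogenation of an α,β-acetylenic ketone, in which the (S,S) catalyst delivers hydride from i-PrOH to the ketone face that gives the (3R) carbinol (alkynyl in the place usually taken by aryl), a catalyst-controlled result matched with the Felkin–Anh preference, so the syn-(2R,3R) amino alcohol forms before methanolysis of the C–Si bond.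

Step 5
Reactants: 7 2-bromo-6-[(5R)-5-(triisopropylsilyloxy)octyl]pyridine; 12 tert-butyl [(2R,3R)-3-hydroxypent-4-yn-2-yl]carbamate
Product: 13 tert-butyl [(2R,3R)-3-hydroxy-5-{6-[(5R)-5-(triisopropylsilyloxy)octyl]pyridin-2-yl}pent-4-yn-2-yl]carbamate
Conditions: Pd(PPh3)2Cl2 (3 mol %), CuI (6 mol %), Et3N/THF (1:1), 50 °C
Reagents that add atoms: none
Why: Sonogashira coupling of the terminal alkyne at the activated 2-bromopyridine joins C4a to the future C8a; free OH, NHBoc and the silyl ether are tolerated and no stereocentre is involved.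

Step 6
Reactants: 13 tert-butyl [(2R,3R)-3-hydroxy-5-{6-[(5R)-5-(triisopropylsilyloxy)octyl]pyridin-2-yl}pent-4-yn-2-yl]carbamate
Product: 14 tert-butyl [(2R,3R)-3-hydroxy-5-{6-[(5R)-5-(triisopropylsilyloxy)octyl]pyridin-2-yl}pentan-2-yl]carbamate
Conditions: H2 (1 atm), 10% Pd/C, EtOAc, rt
Reagents that add atoms: none
Why: Heterogeneous catalytic hydrogenation saturates the alkyne while the pyridine ring, carbamate and silyl ether are inert at 1 atm in a neutral solvent, and the stereocentres are unaffected.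

Step 7
Reactants: 14 tert-butyl [(2R,3R)-3-hydroxy-5-{6-[(5R)-5-(triisopropylsilyloxy)octyl]pyridin-2-yl}pentan-2-yl]carbamate
Product: 16 tert-butyl [(2R,3R,15R)-3-hydroxy-6,10-dioxo-15-(triisopropylsilyloxy)octadecan-2-yl]carbamate, via dihydropyridine 15 (not isolated)
Conditions: Na (6 equiv), NH3 (l)/THF/EtOH, −78 → −33 °C; NH4Cl (s); then 1 M HCl (aq.)/THF, 0 °C → rt
Reagents that add atoms: water, O
Why: Birch reduction of a 2,6-dialkylpyridine gives the 1,4-dihydropyridine, a cyclic bis-enamine whose mild acid hydrolysis releases the 1,5-diketone and ammonia (pyridine as latent 1,5-diketone); Boc, TIPS and both carbinol centres survive.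

Step 8
Reactants: 16 tert-butyl [(2R,3R,15R)-3-hydroxy-6,10-dioxo-15-(triisopropylsilyloxy)octadecan-2-yl]carbamate
Product: 20 (2R,3R)-2-methyl-5-[(5R)-5-(triisopropylsilyloxy)octyl]-2,3,4,6,7,8-hexahydroquinolin-3-ol, via ammonium trifluoroacetate 17 (not isolated), via cyclic imine 18 (not isolated), via aldol adduct 19 (not isolated)
Conditions: TFA/CH2Cl2 (1:4), 0 °C; concentrate; NaHCO3 (aq.)/toluene; then AcOH (20 mol %), 4 Å molecular sieves, toluene, 80 °C
Reagents that add atoms: none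
Why: Proposed new method: loss of Boc frees the C2 amine, which condenses with the ketone that becomes C8a to give Δ1-piperideine 18; only its endocyclic enamine tautomer can reach the ketone that becomes C5 through a six-membered transition state (the exocyclic one would give a cyclobutane), so acid-catalysed enamine aldol addition gives 19, and irreversible dehydration to the conjugated 1-azadiene 20 drains the reversible spiro-Mannich and N,O-ketal side equilibria; the closest known reaction types are the aza-Robinson annulation of 2-alkyl cyclic imines and the aldol cyclisation of pyridine-derived 1,5-diketones, and no stereocentre is created or epimerised (C2 and C3 are not enolisable).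

Step 9
Reactants: 20 (2R,3R)-2-methyl-5-[(5R)-5-(triisopropylsilyloxy)octyl]-2,3,4,6,7,8-hexahydroquinolin-3-ol
Product: 21 (2R,3R,8aR)-2-methyl-5-[(5R)-5-(triisopropylsilyloxy)octyl]-1,2,3,4,6,7,8,8a-octahydroquinolin-3-ol
Conditions: AlMe3 (3 equiv), THF, −78 °C; LiAlH4 (2 equiv), −78 → −40 °C; KNaC4H4O6 (aq.)
Reagents that add atoms: none
Why: Trans-selective LiAlH4/AlMe3 reduction of a cyclic imine, in which aluminium bound to N (and to the C3 alkoxide) forces the C2 methyl pseudoaxial and axial hydride attack at C8a then occurs on the face carrying that methyl and the C3 oxygen, setting (8aR) with H8a cis to the methyl, while the fully substituted β-carbon disfavours 1,4-addition.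

Step 10
Reactants: 21 (2R,3R,8aR)-2-methyl-5-[(5R)-5-(triisopropylsilyloxy)octyl]-1,2,3,4,6,7,8,8a-octahydroquinolin-3-ol
Product: 23 (2R,3R,4aS,5S,8aR)-2-methyl-5-[(5R)-5-(triisopropylsilyloxy)octyl]decahydroquinolin-3-ol, via tetrafluoroborate salt 22 (not isolated)
Conditions: HBF4·OEt2 (1.0 equiv), CH2Cl2, 0 °C; [Ir(cod)(PCy3)(py)]PF6 (10 mol %), H2 (1 atm), CH2Cl2, rt; NaHCO3 (aq.)
Reagents that add atoms: none
Why: Hydroxyl-directed homogeneous hydrogenation, in which the cationic iridium catalyst binds the pseudoaxial homoallylic C3 hydroxyl and adds H2 syn across the tetrasubstituted C4a=C5 bond from that face, setting (4aS) and (5S) with H4a and H5 cis to O3 and H8a (cis ring fusion), the amine being masked as its salt so that it neither poisons the catalyst nor isomerises to an enamine.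

Step 11
Reactants: 23 (2R,3R,4aS,5S,8aR)-2-methyl-5-[(5R)-5-(triisopropylsilyloxy)octyl]decahydroquinolin-3-ol; 24 (2E)-oct-2-enoic acid
Product: 27 (2R,3R,4aS,5S,8aR)-2-methyl-5-[(5R)-5-(triisopropylsilyloxy)octyl]decahydroquinolin-3-yl (2E)-oct-2-enoate, via acid chloride 25 (not isolated), via hydrochloride salt 26 (not isolated)
Conditions: 24, (COCl)2, DMF (cat.), CH2Cl2, 0 °C → rt, concentrate; 23, HCl (2 M in Et2O, 1.1 equiv), CH2Cl2, 0 °C; then 25 (3 equiv), ClCH2CH2Cl, 50 °C; NaHCO3 (aq.), 0 °C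
Reagents that add atoms: none
Why: Chemoselective O-acylation of an amino alcohol under acidic conditions, in which the protonated amine cannot be acylated, the only free hydroxyl (C3) is esterified with retention, and the C5′ oxygen stays blocked as the TIPS ether.

Step 12
Reactants: 27 (2R,3R,4aS,5S,8aR)-2-methyl-5-[(5R)-5-(triisopropylsilyloxy)octyl]decahydroquinolin-3-yl (2E)-oct-2-enoate
Product: 28 (2R,3R,4aS,5S,8aR)-5-[(5R)-5-hydroxyoctyl]-2-methyldecahydroquinolin-3-yl (2E)-oct-2-enoate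
Conditions: HF·pyridine, THF/pyridine, 0 °C → rt; NaHCO3 (aq.), 0 °C
Reagents that add atoms: none
Why: Fluoride-mediated desilylation with the amine protonated frees the C5′ alcohol without ester cleavage, conjugate addition or O-to-N acyl migration, giving the target with C5′ from step 1, C2 from step 3, C3 from step 4, C8a from step 9 and C4a/C5 from step 10.

## Compound list

1 | (2R)-2-propyloxirane ((R)-1,2-epoxypentane) | CCC[C@@H]1CO1 | starting material
2 | allylmagnesium bromide | C=CC[Mg]Br | starting material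
3 | bromomagnesium (4R)-oct-7-en-4-olate | CCC[C@@H](O[Mg]Br)CCC=C | intermediate
4 | triisopropyl{[(4R)-oct-7-en-4-yl]oxy}silane | CCC[C@@H](O[Si](C(C)C)(C(C)C)C(C)C)CCC=C | intermediate
5 | 2,6-dibromopyridine | Brc1cccc(Br)n1 | starting material
6 | 9-[(5R)-5-(triisopropylsilyloxy)octyl]-9-borabicyclo[3.3.1]nonane | CCC[C@@H](O[Si](C(C)C)(C(C)C)C(C)C)CCCCB1C2CCCC1CCC2 | intermediate
7 | 2-bromo-6-[(5R)-5-(triisopropylsilyloxy)octyl]pyridine | CCC[C@@H](O[Si](C(C)C)(C(C)C)C(C)C)CCCCc1cccc(Br)n1 | intermediate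
8 | tert-butyl [(2R)-1-[methoxy(methyl)amino]-1-oxopropan-2-yl]carbamate (N-Boc-D-alanine Weinreb amide) | C[C@@H](NC(=O)OC(C)(C)C)C(=O)N(C)OC | starting material
9 | lithium (trimethylsilyl)acetylide | [Li]C#C[Si](C)(C)C | starting material
10 | tert-butyl [(2R)-3-oxo-5-(trimethylsilyl)pent-4-yn-2-yl]carbamate | C[C@@H](NC(=O)OC(C)(C)C)C(=O)C#C[Si](C)(C)C | intermediate
11 | tert-butyl [(2R,3R)-3-hydroxy-5-(trimethylsilyl)pent-4-yn-2-yl]carbamate | C[C@@H](NC(=O)OC(C)(C)C)[C@H](O)C#C[Si](C)(C)C | intermediate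
12 | tert-butyl [(2R,3R)-3-hydroxypent-4-yn-2-yl]carbamate | C[C@@H](NC(=O)OC(C)(C)C)[C@H](O)C#C | intermediate
13 | tert-butyl [(2R,3R)-3-hydroxy-5-{6-[(5R)-5-(triisopropylsilyloxy)octyl]pyridin-2-yl}pent-4-yn-2-yl]carbamate | CCC[C@@H](O[Si](C(C)C)(C(C)C)C(C)C)CCCCc1cccc(n1)C#C[C@@H](O)[C@@H](C)NC(=O)OC(C)(C)C | intermediate
14 | tert-butyl [(2R,3R)-3-hydroxy-5-{6-[(5R)-5-(triisopropylsilyloxy)octyl]pyridin-2-yl}pentan-2-yl]carbamate | CCC[C@@H](O[Si](C(C)C)(C(C)C)C(C)C)CCCCc1cccc(n1)CC[C@@H](O)[C@@H](C)NC(=O)OC(C)(C)C | intermediate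
15 | tert-butyl [(2R,3R)-3-hydroxy-5-{6-[(5R)-5-(triisopropylsilyloxy)octyl]-1,4-dihydropyridin-2-yl}pentan-2-yl]carbamate | CCC[C@@H](O[Si](C(C)C)(C(C)C)C(C)C)CCCCC1=CCC=C(N1)CC[C@@H](O)[C@@H](C)NC(=O)OC(C)(C)C | intermediate
16 | tert-butyl [(2R,3R,15R)-3-hydroxy-6,10-dioxo-15-(triisopropylsilyloxy)octadecan-2-yl]carbamate (partly as its five-membered lactol) | CCC[C@@H](O[Si](C(C)C)(C(C)C)C(C)C)CCCCC(=O)CCCC(=O)CC[C@@H](O)[C@@H](C)NC(=O)OC(C)(C)C | intermediate
17 | (2R,3R,15R)-3-hydroxy-6,10-dioxo-15-(triisopropylsilyloxy)octadecan-2-aminium trifluoroacetate | CCC[C@@H](O[Si](C(C)C)(C(C)C)C(C)C)CCCCC(=O)CCCC(=O)CC[C@@H](O)[C@@H](C)[NH3+].[O-]C(=O)C(F)(F)F | intermediate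
18 | (2R,3R)-2-methyl-6-[(9R)-4-oxo-9-(triisopropylsilyloxy)dodecyl]-2,3,4,5-tetrahydropyridin-3-ol | CCC[C@@H](O[Si](C(C)C)(C(C)C)C(C)C)CCCCC(=O)CCCC1=N[C@H](C)[C@H](O)CC1 | intermediate
19 | (2R,3R)-2-methyl-5-[(5R)-5-(triisopropylsilyloxy)octyl]-2,3,4,4a,5,6,7,8-octahydroquinoline-3,5-diol (C4a/C5 epimers) | CCC[C@@H](O[Si](C(C)C)(C(C)C)C(C)C)CCCCC1(O)CCCC2=N[C@H](C)[C@H](O)CC12 | intermediate
20 | (2R,3R)-2-methyl-5-[(5R)-5-(triisopropylsilyloxy)octyl]-2,3,4,6,7,8-hexahydroquinolin-3-ol | CCC[C@@H](O[Si](C(C)C)(C(C)C)C(C)C)CCCCC1=C2C[C@@H](O)[C@@H](C)N=C2CCC1 | intermediate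
21 | (2R,3R,8aR)-2-methyl-5-[(5R)-5-(triisopropylsilyloxy)octyl]-1,2,3,4,6,7,8,8a-octahydroquinolin-3-ol | CCC[C@@H](O[Si](C(C)C)(C(C)C)C(C)C)CCCCC1=C2C[C@@H](O)[C@@H](C)N[C@@H]2CCC1 | intermediate
22 | (2R,3R,8aR)-3-hydroxy-2-methyl-5-[(5R)-5-(triisopropylsilyloxy)octyl]-1,2,3,4,6,7,8,8a-octahydroquinolin-1-ium tetrafluoroborate | CCC[C@@H](O[Si](C(C)C)(C(C)C)C(C)C)CCCCC1=C2C[C@@H](O)[C@@H](C)[NH2+][C@@H]2CCC1.F[B-](F)(F)F | intermediate
23 | (2R,3R,4aS,5S,8aR)-2-methyl-5-[(5R)-5-(triisopropylsilyloxy)octyl]decahydroquinolin-3-ol | O[C@@H]1C[C@H]2[C@@H](CCCC[C@@H](CCC)O[Si](C(C)C)(C(C)C)C(C)C)CCC[C@H]2N[C@@H]1C | intermediate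
24 | (2E)-oct-2-enoic acid | CCCCC/C=C/C(=O)O | starting material
25 | (2E)-oct-2-enoyl chloride | CCCCC/C=C/C(=O)Cl | intermediate
26 | (2R,3R,4aS,5S,8aR)-3-hydroxy-2-methyl-5-[(5R)-5-(triisopropylsilyloxy)octyl]decahydroquinolin-1-ium chloride | O[C@@H]1C[C@H]2[C@@H](CCCC[C@@H](CCC)O[Si](C(C)C)(C(C)C)C(C)C)CCC[C@H]2[NH2+][C@@H]1C.[Cl-] | intermediate
27 | (2R,3R,4aS,5S,8aR)-2-methyl-5-[(5R)-5-(triisopropylsilyloxy)octyl]decahydroquinolin-3-yl (2E)-oct-2-enoate | CCCCC/C=C/C(=O)O[C@@H]1C[C@H]2[C@@H](CCCC[C@@H](CCC)O[Si](C(C)C)(C(C)C)C(C)C)CCC[C@H]2N[C@@H]1C | intermediate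
28 | (2R,3R,4aS,5S,8aR)-5-[(5R)-5-hydroxyoctyl]-2-methyldecahydroquinolin-3-yl (2E)-oct-2-enoate | CCCCC/C=C/C(=O)O[C@@H]1C[C@H]2[C@@H](CCCC[C@H](O)CCC)CCC[C@H]2N[C@@H]1C | target

## Step count and risks

Total steps: 12. Longest linear sequence: 10 (steps 1, 2, 5, 6, 7, 8, 9, 10, 11, 12; the alanine branch through steps 3 and 4 is equally long).

The three steps most likely to fail are steps 8, 9 and 11.

Step 8 (one-flask double ring closure). The enamine aldol may stall at the cyclic imine or be diverted to spiro-Mannich products. The fallback sets out from 16 and keeps the nitrogen as its carbamate. Heating 16 with pyridinium p-toluenesulfonate in toluene with water removal condenses the NHBoc group with the ketone that becomes C8a, giving the cyclic ene-carbamate tert-butyl (2R,3R)-3-hydroxy-2-methyl-6-[(9R)-4-oxo-9-(triisopropylsilyloxy)dodecyl]-3,4-dihydropyridine-1(2H)-carboxylate F1. BF3·OEt2 in CH2Cl2 then drives an intramolecular ene-carbamate addition to the remaining ketone (N-acyliminium ion, proton loss from C8, dehydration) to give the dienyl carbamate tert-butyl (2R,3R)-3-hydroxy-2-methyl-5-[(5R)-5-(triisopropylsilyloxy)octyl]-3,4,6,7-tetrahydroquinoline-1(2H)-carboxylate F2. Brief TFA treatment removes the Boc group and the dienamine tautomerises to the azadiene, so the route is rejoined at 20.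

Step 9 (C8a selectivity on a conjugated imine). If hydride addition to the azadiene is unselective, the order of the two reductions is inverted, setting out from 20. Hydroxyl-directed hydrogenation of the C4a=C5 bond with [Ir(cod)(PCy3)(py)]PF6 under H2 in CH2Cl2 (the sp2 nitrogen is flanked on both sides and binds the metal only weakly) first sets C4a and C5 and gives the saturated cyclic imine (2R,3R,4aS,5S)-2-methyl-5-[(5R)-5-(triisopropylsilyloxy)octyl]-2,3,4,4a,5,6,7,8-octahydroquinolin-3-ol F3. This is a plain 2,6-dialkyl-Δ1-piperideine, the substrate class for which LiAlH4/AlMe3 at −78 °C is known to give the 2,6-trans product. That reduction leads directly to 23, bypassing 21.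

Step 11 (acylation of the ammonium salt). If the hindered axial alcohol next to the ammonium centre is too unreactive, or the silyl ether suffers, the nitrogen is masked covalently, setting out from 23. Boc2O gives tert-butyl (2R,3R,4aS,5S,8aR)-3-hydroxy-2-methyl-5-[(5R)-5-(triisopropylsilyloxy)octyl]octahydroquinoline-1(2H)-carboxylate F4. Carbodiimide esterification with 24 (EDCI, DMAP, CH2Cl2) gives tert-butyl (2R,3R,4aS,5S,8aR)-2-methyl-3-{[(2E)-oct-2-enoyl]oxy}-5-[(5R)-5-(triisopropylsilyloxy)octyl]octahydroquinoline-1(2H)-carboxylate F5. TFA in CH2Cl2 at 0 °C removes the Boc group and returns the route to 27.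

Further compounds

F1 | step 8 | tert-butyl (2R,3R)-3-hydroxy-2-methyl-6-[(9R)-4-oxo-9-(triisopropylsilyloxy)dodecyl]-3,4-dihydropyridine-1(2H)-carboxylate | CCC[C@@H](O[Si](C(C)C)(C(C)C)C(C)C)CCCCC(=O)CCCC1=CC[C@@H](O)[C@@H](C)N1C(=O)OC(C)(C)C
F2 | step 8 | tert-butyl (2R,3R)-3-hydroxy-2-methyl-5-[(5R)-5-(triisopropylsilyloxy)octyl]-3,4,6,7-tetrahydroquinoline-1(2H)-carboxylate | CCC[C@@H](O[Si](C(C)C)(C(C)C)C(C)C)CCCCC1=C2C[C@@H](O)[C@@H](C)N(C(=O)OC(C)(C)C)C2=CCC1
F3 | step 9 | (2R,3R,4aS,5S)-2-methyl-5-[(5R)-5-(triisopropylsilyloxy)octyl]-2,3,4,4a,5,6,7,8-octahydroquinolin-3-ol | O[C@@H]1C[C@H]2[C@@H](CCCC[C@@H](CCC)O[Si](C(C)C)(C(C)C)C(C)C)CCCC2=N[C@@H]1C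
F4 | step 11 | tert-butyl (2R,3R,4aS,5S,8aR)-3-hydroxy-2-methyl-5-[(5R)-5-(triisopropylsilyloxy)octyl]octahydroquinoline-1(2H)-carboxylate | O[C@@H]1C[C@H]2[C@@H](CCCC[C@@H](CCC)O[Si](C(C)C)(C(C)C)C(C)C)CCC[C@H]2N(C(=O)OC(C)(C)C)[C@@H]1C
F5 | step 11 | tert-butyl (2R,3R,4aS,5S,8aR)-2-methyl-3-{[(2E)-oct-2-enoyl]oxy}-5-[(5R)-5-(triisopropylsilyloxy)octyl]octahydroquinoline-1(2H)-carboxylate | CCCCC/C=C/C(=O)O[C@@H]1C[C@H]2[C@@H](CCCC[C@@H](CCC)O[Si](C(C)C)(C(C)C)C(C)C)CCC[C@H]2N(C(=O)OC(C)(C)C)[C@@H]1C
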